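**Retrosynthetic overview**
1. The target is an unsymmetrical ether dimer of one monomer (4,6,8-trihydroxy-7-methoxy-3-methylisochroman-1-one). The C4–O–C6' ether is cut by an invertive Mitsunobu reaction into a cis-(3R,4R) 4-hydroxy monomer (unit A, electrophile) and the 6'-phenol of the same monomer after inversion at C4' (unit B).
2. The common monomer 10 comes from a one-pot anionic [4+2] annulation of an ortho-lithiated lithium benzoate (C4a carbanion and carboxylate oxygen O2, 1,4-related through C8a–C1) with (S)-2-(tosyloxy)propanal (aldehyde carbon = C4, sulfonate carbon = C3). Addition makes C4a–C4 and SN2 lactonisation makes O2–C3.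
3. Enabling feature: C4a–H is the only hydrogen ortho to the carboxyl carbon C1 on the benzene ring (C8 bears oxygen), so the carboxylate alone directs metalation there. C3–C4 of the lactone ring is a lactaldehyde unit (C4 at the aldehyde level, C3 an oxygen-bearing methyl carbinol), which a lactate sulfonate supplies. The 6-OH, para to the lactone carbonyl, is the acidic phenol used for the ether link.
4. Ring order: the benzene ring is bought (2-methoxyresorcinol, then carboxylated); the lactone ring is closed once in the key step and that product serves both halves; ether formation and deprotection finish the route.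

Key step: step 5

Remark: the tosyloxy group of 7 is assumed not to chelate lithium, so the Cornforth–Felkin (anti) mode is taken to govern the addition in step 5; 1 and 6 are taken as commercial.

**Step 1**
Reactants: 1 2-methoxyresorcinol (2-methoxybenzene-1,3-diol)
Product: 2 2,4-dihydroxy-3-methoxybenzoic acid
Conditions: KHCO3, H2O, 100 °C under CO2; then aq. HCl
Reagents that add atoms: carbon dioxide (delivered from KHCO3), O=C=O
Why: Kolbe–Schmitt carboxylation of a resorcinol takes place ortho to one hydroxyl and para to the other, and since C2 is blocked by the methoxy group the two equivalent positions C4/C6 should give a single acid, as in the beta-resorcylic acid synthesis.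

**Step 2**
Reactants: 2 2,4-dihydroxy-3-methoxybenzoic acid
Product: 3 triisopropylsilyl 2-hydroxy-3-methoxy-4-(triisopropylsilyloxy)benzoate
Conditions: TIPSCl (2.1 equiv), imidazole, DMF, 0 °C to rt
Reagents that add atoms: triisopropylsilyl chloride, CC(C)[Si](Cl)(C(C)C)C(C)C
Why: Chemoselective silylation should take the carboxylic acid and the more acidic, unhindered 4-hydroxyl, while the 2-hydroxyl, hydrogen-bonded to the carbonyl and flanked by the methoxy group, is left free towards the bulky silyl chloride.

**Step 3**
Reactants: 3 triisopropylsilyl 2-hydroxy-3-methoxy-4-(triisopropylsilyloxy)benzoate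
Product: 5 3-methoxy-2-(methoxymethoxy)-4-(triisopropylsilyloxy)benzoic acid, via MOM-protected silyl ester 4 (not isolated)
Conditions: MOMCl, i-Pr2NEt, CH2Cl2, 0 to 40 °C; then K2CO3, MeOH/H2O, 0 °C; cold aq. HCl to pH 4
Reagents that add atoms: chloromethyl methyl ether, COCCl
Why: Williamson-type MOM etherification of the remaining phenol is followed by mild basic hydrolysis of the silyl ester, which is attacked at silicon far faster than the aryl silyl ether and leaves the MOM acetal intact.

**Step 4**
Reactants: 6 ethyl (S)-2-(tosyloxy)propanoate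
Product: 7 (S)-2-(tosyloxy)propanal
Conditions: i-Bu2AlH (1.1 equiv), CH2Cl2, −78 °C; KNaC4H4O6 (aq); used cold and unpurified
Reagents that add atoms: none
Why: Partial reduction of the ester at −78 °C stops at the aluminium hemiacetal (DIBAL reduction), so the aldehyde should be released on work-up without touching the sulfonate or the lactate-derived stereocentre.

**Step 5**
Reactants: 5 3-methoxy-2-(methoxymethoxy)-4-(triisopropylsilyloxy)benzoic acid; 7 (S)-2-(tosyloxy)propanal
Product: 10 (3R,4R)-4-hydroxy-7-methoxy-8-(methoxymethoxy)-3-methyl-6-(triisopropylsilyloxy)isochroman-1-one, via dilithiated benzoate 8 (not isolated), via anti hydroxy tosylate lithium salt 9 (not isolated)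
Conditions: s-BuLi (2.2 equiv), TMEDA, THF, −78 °C; then 7, −78 °C; AcOH (1.2 equiv), −78 °C; then DMF, 50 °C
Reagents that add atoms: none
Why: Two equivalents of s-BuLi/TMEDA deprotonate the acid and then, by proximity to the lithium carboxylate, the only C–H ortho to it (C6 of the benzoate, the future C4a); this aryllithium adds to the aldehyde carbon of 7 (C4a–C4 bond), AcOH protonates the alkoxide so that it cannot close to an epoxide, and on warming the carboxylate displaces the secondary tosylate by SN2 (O2–C3 bond). The closest known reaction types are the directed ortho-lithiation of unprotected 2-alkoxybenzoic acids with aldehyde trapping, Cornforth–Felkin additions of organolithiums to alpha-sulfonyloxy and alpha-halo aldehydes, and the invertive lactonisation of hydroxy-acid sulfonates. The lactone ring is closed in the 6-exo-tet mode. C3 is controlled by the lactate-derived (S) sulfonate centre, which the SN2 closure inverts to R, and C4 by 1,2-induction from that centre: attack anti to the C–OTs bond should give the anti adduct 9 and hence the (4R) cis lactone. The step needs lithiation at C6 and not at C5, which is secured because C6 is the only position next to the carboxylate, O4 carries the bulky non-coordinating TIPS group, and the coordinating MOM group sits on O2, whose two neighbours are substituted; it also needs alkylation of the carboxylate and not of the alkoxide, which the AcOH quench secures.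

**Step 6**
Reactants: 10 (3R,4R)-4-hydroxy-7-methoxy-8-(methoxymethoxy)-3-methyl-6-(triisopropylsilyloxy)isochroman-1-one
Product: 11 (3R,4S)-7-methoxy-8-(methoxymethoxy)-3-methyl-1-oxo-6-(triisopropylsilyloxy)isochroman-4-yl formate
Conditions: HCO2H, PPh3, DIAD, THF, 0 °C to rt
Reagents that add atoms: formic acid, OC=O
Why: Mitsunobu esterification displaces the alkoxyphosphonium ion by SN2 and so should invert C4 to S, giving the trans arrangement of unit B and masking its 4-hydroxyl as a formate.

**Step 7**
Reactants: 11 (3R,4S)-7-methoxy-8-(methoxymethoxy)-3-methyl-1-oxo-6-(triisopropylsilyloxy)isochroman-4-yl formate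
Product: 12 (3R,4S)-6-hydroxy-7-methoxy-8-(methoxymethoxy)-3-methyl-1-oxoisochroman-4-yl formate
Conditions: HF·pyridine, pyridine, THF, 0 °C to rt
Reagents that add atoms: none
Why: Fluoride cleaves the aryl silyl ether, whose phenoxide para to the lactone carbonyl is a good leaving group, and the weakly acidic medium should leave the formate, the MOM acetal and the lactone untouched.

**Step 8**
Reactants: 10 (3R,4R)-4-hydroxy-7-methoxy-8-(methoxymethoxy)-3-methyl-6-(triisopropylsilyloxy)isochroman-1-one; 12 (3R,4S)-6-hydroxy-7-methoxy-8-(methoxymethoxy)-3-methyl-1-oxoisochroman-4-yl formate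
Product: 13 (3R,4S)-6-{[(3R,4S)-7-methoxy-8-(methoxymethoxy)-3-methyl-1-oxo-6-(triisopropylsilyloxy)isochroman-4-yl]oxy}-7-methoxy-8-(methoxymethoxy)-3-methyl-1-oxoisochroman-4-yl formate
Conditions: PPh3, DIAD, toluene, 0 °C to rt
Reagents that add atoms: none
Why: In this Mitsunobu etherification the 6-hydroxyl of 12, acidic because it is para to the lactone carbonyl, is the only pronucleophile and should displace the activated cis C4 oxygen of 10 with inversion, creating the C4–O–C6' ether and the (4S) trans centre of unit A.

**Step 9**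
Reactants: 13 (protected dimer from step 8)
Product: 14 (3R,4S)-6-{[(3R,4S)-6-hydroxy-7-methoxy-8-(methoxymethoxy)-3-methyl-1-oxoisochroman-4-yl]oxy}-7-methoxy-8-(methoxymethoxy)-3-methyl-1-oxoisochroman-4-yl formate
Conditions: HF·pyridine, pyridine, THF, 0 °C to rt
Reagents that add atoms: none
Why: The same fluoride cleavage of the activated aryl silyl ether as in step 7 should free the 6-hydroxyl of unit A without affecting the formate, the MOM acetals or the benzylic aryl ether.

**Step 10**
Reactants: 14 (desilylated dimer from step 9)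
Product: 15 (3R,4S)-4-{[(3R,4S)-4,8-dihydroxy-7-methoxy-3-methyl-1-oxoisochroman-6-yl]oxy}-6,8-dihydroxy-7-methoxy-3-methylisochroman-1-one
Conditions: HCl (cat.), MeOH, 0 °C to rt
Reagents that add atoms: none
Why: Acid-catalysed acetal exchange with methanol removes both MOM groups (assisted by the neighbouring carbonyl) and transesterifies the formate, while the benzylic aryl ether should survive because its cation would be poorly stabilised (ring oxygens at C6 and C8 meta, the flanked 7-methoxy twisted, carbonyl ortho).

**Compound list**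
1 | 2-methoxyresorcinol | COc1c(O)cccc1O | starting material
2 | 2,4-dihydroxy-3-methoxybenzoic acid | COc1c(O)ccc(C(=O)O)c1O | intermediate
3 | triisopropylsilyl 2-hydroxy-3-methoxy-4-(triisopropylsilyloxy)benzoate | COc1c(O[Si](C(C)C)(C(C)C)C(C)C)ccc(C(=O)O[Si](C(C)C)(C(C)C)C(C)C)c1O | intermediate
4 | triisopropylsilyl 3-methoxy-2-(methoxymethoxy)-4-(triisopropylsilyloxy)benzoate | COCOc1c(OC)c(O[Si](C(C)C)(C(C)C)C(C)C)ccc1C(=O)O[Si](C(C)C)(C(C)C)C(C)C | intermediate
5 | 3-methoxy-2-(methoxymethoxy)-4-(triisopropylsilyloxy)benzoic acid | COCOc1c(OC)c(O[Si](C(C)C)(C(C)C)C(C)C)ccc1C(=O)O | intermediate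
6 | ethyl (S)-2-(tosyloxy)propanoate | CCOC(=O)[C@H](C)OS(=O)(=O)c1ccc(C)cc1 | starting material
7 | (S)-2-(tosyloxy)propanal | C[C@H](OS(=O)(=O)c1ccc(C)cc1)C=O | intermediate
8 | lithium 6-lithio-3-methoxy-2-(methoxymethoxy)-4-(triisopropylsilyloxy)benzoate | [Li]c1cc(O[Si](C(C)C)(C(C)C)C(C)C)c(OC)c(OCOC)c1C(=O)O[Li] | intermediate
9 | lithium 6-[(1R,2S)-1-hydroxy-2-(tosyloxy)propyl]-3-methoxy-2-(methoxymethoxy)-4-(triisopropylsilyloxy)benzoate | COCOc1c(OC)c(O[Si](C(C)C)(C(C)C)C(C)C)cc([C@@H](O)[C@H](C)OS(=O)(=O)c2ccc(C)cc2)c1C(=O)[O-].[Li+] | intermediate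
10 | (3R,4R)-4-hydroxy-7-methoxy-8-(methoxymethoxy)-3-methyl-6-(triisopropylsilyloxy)isochroman-1-one | COc1c(O[Si](C(C)C)(C(C)C)C(C)C)cc2c(c1OCOC)C(=O)O[C@H](C)[C@@H]2O | intermediate
11 | (3R,4S)-7-methoxy-8-(methoxymethoxy)-3-methyl-1-oxo-6-(triisopropylsilyloxy)isochroman-4-yl formate | COc1c(O[Si](C(C)C)(C(C)C)C(C)C)cc2c(c1OCOC)C(=O)O[C@H](C)[C@H]2OC=O | intermediate
12 | (3R,4S)-6-hydroxy-7-methoxy-8-(methoxymethoxy)-3-methyl-1-oxoisochroman-4-yl formate | COc1c(O)cc2c(c1OCOC)C(=O)O[C@H](C)[C@H]2OC=O | intermediate
13 | (3R,4S)-6-{[(3R,4S)-7-methoxy-8-(methoxymethoxy)-3-methyl-1-oxo-6-(triisopropylsilyloxy)isochroman-4-yl]oxy}-7-methoxy-8-(methoxymethoxy)-3-methyl-1-oxoisochroman-4-yl formate | COc1c(O[Si](C(C)C)(C(C)C)C(C)C)cc2c(c1OCOC)C(=O)O[C@H](C)[C@H]2Oc1cc2c(c(OCOC)c1OC)C(=O)O[C@H](C)[C@H]2OC=O | intermediate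
14 | (3R,4S)-6-{[(3R,4S)-6-hydroxy-7-methoxy-8-(methoxymethoxy)-3-methyl-1-oxoisochroman-4-yl]oxy}-7-methoxy-8-(methoxymethoxy)-3-methyl-1-oxoisochroman-4-yl formate | COc1c(O)cc2c(c1OCOC)C(=O)O[C@H](C)[C@H]2Oc1cc2c(c(OCOC)c1OC)C(=O)O[C@H](C)[C@H]2OC=O | intermediate
15 | (3R,4S)-4-{[(3R,4S)-4,8-dihydroxy-7-methoxy-3-methyl-1-oxoisochroman-6-yl]oxy}-6,8-dihydroxy-7-methoxy-3-methylisochroman-1-one | COc1c(O)cc2c(c1O)C(=O)O[C@H](C)[C@H]2Oc1cc2c(c(O)c1OC)C(=O)O[C@H](C)[C@H]2O | target

**Totals**
Total step count: 10. Longest linear sequence: 9 steps (steps 1, 2, 3, 5, 6, 7, 8, 9, 10; step 4 is a one-step side branch).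

**Steps most likely to fail**

Step 5. What may go wrong: deprotonation of the alpha-sulfonyloxy aldehyde by the aryllithium (enolisation and racemisation), erosion of the anti facial selectivity, or closure of the alkoxide to an epoxide before the carboxylate attacks. The fallback removes the diastereoselective addition and sets both centres by catalyst control. It sets out from 5 and 6. Ester 6 is converted with MeNHOMe·HCl and i-PrMgCl into N-methoxy-N-methyl-(S)-2-(tosyloxy)propanamide F1. The dilithio species from 5 (same metalation) is acylated with F1, and the resulting keto carboxylate displaces the now alpha-keto tosylate to give 7-methoxy-8-(methoxymethoxy)-3-methyl-6-(triisopropylsilyloxy)isochromane-1,4-dione F2, whose C3 centre is labile. Asymmetric transfer hydrogenation with dynamic kinetic resolution (RuCl(p-cymene)[(S,S)-TsDPEN], HCO2H/Et3N; ligand hand chosen by the usual aryl ketone model) should then give the cis alcohol, and the route is rejoined at 10.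

Step 8. What may go wrong: elimination from the alkoxyphosphonium ion towards the isocoumarin (the C3 hydrogen is anti to the leaving group), or partial ionisation with incomplete inversion. The fallback changes from an invertive SN2 to a stereoconvergent SN1 etherification. It sets out from 10, which with Cl3CCN and catalytic DBU gives (3R,4R)-7-methoxy-8-(methoxymethoxy)-3-methyl-1-oxo-6-(triisopropylsilyloxy)isochroman-4-yl 2,2,2-trichloroacetimidate F3. Activation with catalytic TMSOTf in CH2Cl2 at −40 °C in the presence of phenol 12 should generate the benzylic cation, which the phenol is expected to attack anti to the 3-methyl group to give the trans ether, and the route is rejoined at 13.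

Step 10. What may go wrong: acid-promoted translactonisation of the freed 4'-hydroxy lactone to the five-membered phthalide, or solvolysis of the benzylic aryl ether. The fallback replaces the one-pot protic solvolysis by two non-protic unmasking events. It sets out from 14. Chelation-assisted acetal cleavage with MgBr2·OEt2 and n-BuSH in CH2Cl2/Et2O should remove the two MOM groups next to the carbonyls and give (3R,4S)-6-{[(3R,4S)-6,8-dihydroxy-7-methoxy-3-methyl-1-oxoisochroman-4-yl]oxy}-8-hydroxy-7-methoxy-3-methyl-1-oxoisochroman-4-yl formate F4. Aminolysis of the formate with NH3 in MeOH at 0 °C then rejoins the route at 15.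

**Further compounds**
F1 | step 5 | N-methoxy-N-methyl-(S)-2-(tosyloxy)propanamide | C[C@H](OS(=O)(=O)c1ccc(C)cc1)C(=O)N(C)OC
F2 | step 5 | 7-methoxy-8-(methoxymethoxy)-3-methyl-6-(triisopropylsilyloxy)isochromane-1,4-dione | COc1c(O[Si](C(C)C)(C(C)C)C(C)C)cc2c(c1OCOC)C(=O)OC(C)C2=O
F3 | step 8 | (3R,4R)-7-methoxy-8-(methoxymethoxy)-3-methyl-1-oxo-6-(triisopropylsilyloxy)isochroman-4-yl 2,2,2-trichloroacetimidate | COc1c(O[Si](C(C)C)(C(C)C)C(C)C)cc2c(c1OCOC)C(=O)O[C@H](C)[C@@H]2OC(=N)C(Cl)(Cl)Cl
F4 | step 10 | (3R,4S)-6-{[(3R,4S)-6,8-dihydroxy-7-methoxy-3-methyl-1-oxoisochroman-4-yl]oxy}-8-hydroxy-7-methoxy-3-methyl-1-oxoisochroman-4-yl formate | COc1c(O)cc2c(c1O)C(=O)O[C@H](C)[C@H]2Oc1cc2c(c(O)c1OC)C(=O)O[C@H](C)[C@H]2OC=O
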